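The route forms the trisubstituted C2=C3 alkene inside a temporary ring. In the target the C3 methyl is cis to C1, and C1 is ortho to the phenol oxygen on the arene. Tying that oxygen to the C3 methyl carbon as an ester carbonyl lets ring-closing metathesis of an aryl 2-alkylacrylate with the ortho-allyl group form C2=C3 in a seven-membered benzoxepinone, where only the required geometry can exist. The precursor is the 2-allyl-4-methoxy-6-methylphenyl ester of the C4–C16 2-methylene acid, with the C5 hydroxyl as triethylsilyl ether and the C14 hydroxyl on the preformed tetrahydrofuran ring as tert-butyldimethylsilyl ether. Lactone reduction and deoxygenation then reveal the phenol and the methyl.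

Key step: step 16

Numbering: C1–C16 are the side-chain atoms of the target (C1 benzylic, C5 the acetoxy carbon, C12, C14 and C15 in the tetrahydrofuran ring); C1 of geranyl acetate becomes C5 and its C8 becomes C12.
Assumption: in step 12 the (R,R)-ligand is taken to direct the allyl group to the Re face of the aldehyde (giving 5R); the sense is set by the ligand alone, so the (S,S)-ligand serves if the opposite sense is found.

Step 1
Reactants: 1 4-methoxy-2-methylphenol; 2 allyl bromide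
Product: 3 allyl 4-methoxy-2-methylphenyl ether
Conditions: K2CO3, acetone, reflux
Reagents that add atoms: none
Why: Williamson ether synthesis, the phenoxide displacing bromide from the primary allylic halide by SN2.

Step 2
Reactants: 3 allyl 4-methoxy-2-methylphenyl ether
Product: 5 2-allyl-4-methoxy-6-methylphenol, via Claisen dienone 4 (not isolated)
Conditions: PhNEt2, 190 °C
Reagents that add atoms: none
Why: The aromatic Claisen rearrangement ([3,3]-sigmatropic) can deliver the allyl group only to the one unsubstituted ortho carbon, and dienone 4 then tautomerises to the phenol.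

Step 3
Reactants: 6 geranyl acetate
Product: 7 (2E,6E)-8-hydroxy-3,7-dimethylocta-2,6-dien-1-yl acetate
Conditions: SeO2 (0.5 equiv), salicylic acid (0.1 equiv), t-BuOOH (3 equiv), CH2Cl2, rt
Reagents that add atoms: tert-butyl hydroperoxide, CC(C)(C)OO (terminal oxidant; the oxygen is relayed by SeO2, O=[Se]=O)
Why: Riley allylic oxidation (ene reaction, then [2,3]-sigmatropic shift) is selective for the (E)-methyl group of the terminal trisubstituted alkene, the C6=C7 alkene being deactivated by its allylic acetate.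

Step 4
Reactants: 7 (2E,6E)-8-hydroxy-3,7-dimethylocta-2,6-dien-1-yl acetate
Product: 8 (2E,6E)-3,7-dimethyl-8-oxoocta-2,6-dien-1-yl acetate
Conditions: MnO2 (excess), CH2Cl2, rt
Reagents that add atoms: none
Why: MnO2 oxidation of a primary allylic alcohol should give the C12 enal without touching the acetate or the alkene geometry, and it converges any aldehyde already formed in step 3.

Step 5
Reactants: 8 (2E,6E)-3,7-dimethyl-8-oxoocta-2,6-dien-1-yl acetate
Product: 10 (2E,6E,8S)-8-hydroxy-3,7-dimethylundeca-2,6,10-trien-1-yl acetate, via borinate ester 9 (not isolated)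
Conditions: (−)-Ipc2B(allyl) [from (+)-α-pinene] (1.3 equiv), Et2O, −78 °C; then NaBO3·4H2O, THF/H2O, rt
Reagents that add atoms: (−)-B-allyldiisopinocampheylborane, C=CCB([C@@H]1C[C@@H]2C[C@H]([C@H]1C)C2(C)C)[C@@H]1C[C@@H]2C[C@H]([C@H]1C)C2(C)C
Why: Asymmetric allylboration through a chair-like six-membered transition state, in which the (+)-α-pinene-derived reagent adds to the Si face of the enal and so sets C12 as S under reagent control.

Step 6
Reactants: 10 (2E,6E,8S)-8-hydroxy-3,7-dimethylundeca-2,6,10-trien-1-yl acetate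
Product: 11 (2E,6E,8S)-8-hydroxy-3,7,11-trimethyldodeca-2,6,10-trien-1-yl acetate
Conditions: 2-methyl-2-butene (excess), second-generation Grubbs catalyst (H2IMes)(PCy3)Cl2Ru=CHPh (3 mol %), CH2Cl2, 40 °C
Reagents that add atoms: 2-methyl-2-butene, CC=C(C)C
Why: Olefin cross-metathesis exchanges the terminal methylidene for an isopropylidene group (C15 and its two methyls) with loss of propene, the trisubstituted alkenes being inert to the catalyst.

Step 7
Reactants: 11 (2E,6E,8S)-8-hydroxy-3,7,11-trimethyldodeca-2,6,10-trien-1-yl acetate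
Product: 12 (2E,6E,8S)-3,7,11-trimethyldodeca-2,6,10-triene-1,8-diyl diacetate
Conditions: Ac2O, pyridine, DMAP (cat.), CH2Cl2, 0 °C to rt
Reagents that add atoms: acetic anhydride, CC(=O)OC(C)=O
Why: DMAP-catalysed acylation of the C12 hydroxyl, which makes C10=C11 an allylic-ester alkene like C6=C7 and so leaves C14=C15 as the only electron-rich alkene for step 8.

Step 8
Reactants: 12 (2E,6E,8S)-3,7,11-trimethyldodeca-2,6,10-triene-1,8-diyl diacetate
Product: 13 (2E,6E,8S)-9-[(2S)-3,3-dimethyloxiran-2-yl]-3,7-dimethylnona-2,6-diene-1,8-diyl diacetate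
Conditions: L-fructose-derived Shi ketone (0.3 equiv), KHSO5 (as Oxone, 2KHSO5·KHSO4·K2SO4), K2CO3, Bu4NHSO4 (cat.), MeCN/CH2(OMe)2, aq. Na2B4O7 buffer, 0 °C
Reagents that add atoms: potassium peroxymonosulfate, [K+].[O-]S(=O)(=O)OO
Why: Shi asymmetric epoxidation by the chiral dioxirane (spiro transition state) should take place at C14=C15, the only alkene without an allylic ester, and the L-fructose-derived ketone delivers oxygen to the face that gives 14S.

Step 9
Reactants: 13 (2E,6E,8S)-9-[(2S)-3,3-dimethyloxiran-2-yl]-3,7-dimethylnona-2,6-diene-1,8-diyl diacetate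
Product: 15 (3S,5S)-5-[(2E,6E)-8-hydroxy-6-methylocta-2,6-dien-2-yl]-2,2-dimethyltetrahydrofuran-3-ol, via epoxy diol 14 (not isolated)
Conditions: K2CO3 (0.3 equiv), MeOH, 0 °C to rt; filtration through silica, solvent exchange; then camphor-10-sulfonic acid (0.2 equiv), CH2Cl2, 0 °C
Reagents that add atoms: none
Why: Zemplén-type methanolysis frees the C12 and C5 hydroxyls, and acid-catalysed 5-endo epoxide opening by the C12 hydroxyl at the tertiary C15 (not a stereocentre) closes the tetrahydrofuran ring with C12 and C14 unchanged.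

Step 10
Reactants: 15 (3S,5S)-5-[(2E,6E)-8-hydroxy-6-methylocta-2,6-dien-2-yl]-2,2-dimethyltetrahydrofuran-3-ol
Product: 16 (2E,6E)-7-[(2S,4S)-4-hydroxy-5,5-dimethyltetrahydrofuran-2-yl]-3-methylocta-2,6-dienal
Conditions: MnO2 (excess), CH2Cl2, rt
Reagents that add atoms: none
Why: MnO2 oxidation is chemoselective for the primary allylic C5 alcohol and leaves the non-allylic secondary C14 hydroxyl alone.

Step 11
Reactants: 16 (2E,6E)-7-[(2S,4S)-4-hydroxy-5,5-dimethyltetrahydrofuran-2-yl]-3-methylocta-2,6-dienal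
Product: 17 (2E,6E)-7-[(2S,4S)-4-(tert-butyldimethylsilyloxy)-5,5-dimethyltetrahydrofuran-2-yl]-3-methylocta-2,6-dienal
Conditions: TBSOTf (1.2 equiv), 2,6-lutidine (2 equiv), CH2Cl2, −78 °C
Reagents that add atoms: tert-butyldimethylsilyl triflate, CC(C)(C)[Si](C)(C)OS(=O)(=O)C(F)(F)F
Why: Silylation with the silyl triflate caps the hindered C14 hydroxyl, the only hydroxyl present, at a temperature at which the enal is not enolised.

Step 12
Reactants: 17 (2E,6E)-7-[(2S,4S)-4-(tert-butyldimethylsilyloxy)-5,5-dimethyltetrahydrofuran-2-yl]-3-methylocta-2,6-dienal; 18 methyl 2-(bromomethyl)acrylate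
Product: 20 methyl (4R,5E,9E)-10-[(2S,4S)-4-(tert-butyldimethylsilyloxy)-5,5-dimethyltetrahydrofuran-2-yl]-4-hydroxy-6-methyl-2-methylideneundeca-5,9-dienoate, via trimethylsilyl ether 19 (not isolated)
Conditions: CrCl2 (10 mol %), (R,R)-1,8-bis(4-isopropyl-4,5-dihydrooxazol-2-yl)carbazole ligand (12 mol %), i-Pr2NEt (30 mol %), Mn powder (2 equiv), Me3SiCl (1.5 equiv), THF, rt; then 0.5 M aq. citric acid, THF, 0 °C
Reagents that add atoms: none
Why: Catalytic asymmetric Nozaki–Hiyama–Kishi 2-(alkoxycarbonyl)allylation adds the allylchromium species 1,2 to the enal on the Re face under ligand control (C5 = R), and in situ O-silylation turns the chromium over and blocks lactonisation.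

Step 13
Reactants: 20 methyl (4R,5E,9E)-10-[(2S,4S)-4-(tert-butyldimethylsilyloxy)-5,5-dimethyltetrahydrofuran-2-yl]-4-hydroxy-6-methyl-2-methylideneundeca-5,9-dienoate
Product: 21 methyl (4R,5E,9E)-10-[(2S,4S)-4-(tert-butyldimethylsilyloxy)-5,5-dimethyltetrahydrofuran-2-yl]-6-methyl-2-methylidene-4-(triethylsilyloxy)undeca-5,9-dienoate
Conditions: TESCl (1.3 equiv), imidazole (2.5 equiv), CH2Cl2, 0 °C
Reagents that add atoms: chlorotriethylsilane, CC[Si](Cl)(CC)CC
Why: Silyl ether formation caps the C5 hydroxyl, which must never be free next to an activated ester because it would close the γ-lactone, and triethylsilyl can later be removed beside the two tert-butyldimethylsilyl ethers.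

Step 14
Reactants: 21 methyl (4R,5E,9E)-10-[(2S,4S)-4-(tert-butyldimethylsilyloxy)-5,5-dimethyltetrahydrofuran-2-yl]-6-methyl-2-methylidene-4-(triethylsilyloxy)undeca-5,9-dienoate
Product: 22 (4R,5E,9E)-10-[(2S,4S)-4-(tert-butyldimethylsilyloxy)-5,5-dimethyltetrahydrofuran-2-yl]-6-methyl-2-methylidene-4-(triethylsilyloxy)undeca-5,9-dienoic acid
Conditions: Me3SnOH (6 equiv), ClCH2CH2Cl, 80 °C; cold dilute aq. KHSO4 wash
Reagents that add atoms: trimethyltin hydroxide, C[Sn](C)(C)O
Why: Tin hydroxide-mediated ester hydrolysis is near-neutral, so both silyl ethers and the acrylate should survive where aqueous alkali might strip the triethylsilyl group.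

Step 15
Reactants: 22 (4R,5E,9E)-10-[(2S,4S)-4-(tert-butyldimethylsilyloxy)-5,5-dimethyltetrahydrofuran-2-yl]-6-methyl-2-methylidene-4-(triethylsilyloxy)undeca-5,9-dienoic acid; 5 2-allyl-4-methoxy-6-methylphenol
Product: 23 2-allyl-4-methoxy-6-methylphenyl (4R,5E,9E)-10-[(2S,4S)-4-(tert-butyldimethylsilyloxy)-5,5-dimethyltetrahydrofuran-2-yl]-6-methyl-2-methylidene-4-(triethylsilyloxy)undeca-5,9-dienoate
Conditions: EDC·HCl (1.5 equiv), DMAP (0.3 equiv), CH2Cl2, 0 °C to rt
Reagents that add atoms: none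
Why: Steglich-type carbodiimide esterification through the acylpyridinium ion acylates even a 2,6-disubstituted phenol, and no other hydroxyl is free.

Step 16
Reactants: 23 2-allyl-4-methoxy-6-methylphenyl (4R,5E,9E)-10-[(2S,4S)-4-(tert-butyldimethylsilyloxy)-5,5-dimethyltetrahydrofuran-2-yl]-6-methyl-2-methylidene-4-(triethylsilyloxy)undeca-5,9-dienoate
Product: 24 3-[(2R,3E,7E)-8-[(2S,4S)-4-(tert-butyldimethylsilyloxy)-5,5-dimethyltetrahydrofuran-2-yl]-4-methyl-2-(triethylsilyloxy)nona-3,7-dien-1-yl]-7-methoxy-9-methyl-1-benzoxepin-2(5H)-one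
Conditions: second-generation Hoveyda–Grubbs catalyst (H2IMes)Cl2Ru=CH(C6H4-2-O-i-Pr) (2 × 5 mol %), 1,4-benzoquinone (20 mol %), toluene (2 mM), 80 °C, argon sparge
Reagents that add atoms: none
Why: The catalyst initiates at the monosubstituted allyl alkene to give an arylmethyl-substituted ruthenium alkylidene, which adds intramolecularly to the 1,1-disubstituted acrylate alkene; cycloreversion of the ruthenacyclobutane releases the lactone and Ru=CH2, and ethene is swept out to drive the closure. The closest known reaction type is ring-closing metathesis of 2-allylaryl acrylates to 1-benzoxepin-2(5H)-ones and of 2-substituted acrylate esters to α-substituted unsaturated lactones. The ring closes by joining the two terminal alkene carbons (the future C2 and C3) into a seven-membered lactone; the ortho relationship on the arene holds the two alkenes close and high dilution suppresses dimerisation. No stereocentre is formed, and C5, C12 and C14 are spectators. Site selectivity among five alkenes is needed and is secured because only the two terminal alkenes can react, the three trisubstituted alkenes being inert, while 1,4-benzoquinone suppresses migration of the allyl double bond. Alkene geometry is secured by the ring, in which the lactone carbonyl carbon and C1 are necessarily cis across C2=C3, the arrangement that becomes 2E once that carbon is reduced to the methyl.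

Step 17
Reactants: 24 3-[(2R,3E,7E)-8-[(2S,4S)-4-(tert-butyldimethylsilyloxy)-5,5-dimethyltetrahydrofuran-2-yl]-4-methyl-2-(triethylsilyloxy)nona-3,7-dien-1-yl]-7-methoxy-9-methyl-1-benzoxepin-2(5H)-one
Product: 25 2-[(2Z,5R,6E,10E)-11-[(2S,4S)-4-(tert-butyldimethylsilyloxy)-5,5-dimethyltetrahydrofuran-2-yl]-3-(hydroxymethyl)-7-methyl-5-(triethylsilyloxy)dodeca-2,6,10-trien-1-yl]-4-methoxy-6-methylphenol
Conditions: i-Bu2AlH (4 equiv), CH2Cl2, −78 °C; aq. KNaC4H4O6 work-up
Reagents that add atoms: none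
Why: Hydride reduction of the aryl lactone (1,2-selective) opens the temporary ring to the phenol and the C3 hydroxymethyl group, at low temperature so that the aryloxide cannot add back to the transient enal.

Step 18
Reactants: 25 2-[(2Z,5R,6E,10E)-11-[(2S,4S)-4-(tert-butyldimethylsilyloxy)-5,5-dimethyltetrahydrofuran-2-yl]-3-(hydroxymethyl)-7-methyl-5-(triethylsilyloxy)dodeca-2,6,10-trien-1-yl]-4-methoxy-6-methylphenol
Product: 27 [(2Z,4R,5E,9E)-2-[2-[2-(tert-butyldimethylsilyloxy)-5-methoxy-3-methylphenyl]ethylidene]-10-[(2S,4S)-4-(tert-butyldimethylsilyloxy)-5,5-dimethyltetrahydrofuran-2-yl]-6-methyl-4-(triethylsilyloxy)undeca-5,9-dien-1-ol], via sodium phenoxide 26 (not isolated)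
Conditions: NaH (1.0 equiv), THF, 0 °C; then TBSCl (1.05 equiv), 0 °C to rt
Reagents that add atoms: tert-butyldimethylsilyl chloride, CC(C)(C)[Si](C)(C)Cl
Why: One equivalent of base deprotonates only the phenol, which is about six pKa units more acidic than the alcohol, so O-silylation should occur at the phenoxide alone.

Step 19
Reactants: 27 aryl tert-butyldimethylsilyl ether of 25
Product: 29 tert-butyldimethylsilyl ether of 2-[(2E,5R,6E,10E)-11-[(2S,4S)-4-(tert-butyldimethylsilyloxy)-5,5-dimethyltetrahydrofuran-2-yl]-3,7-dimethyl-5-(triethylsilyloxy)dodeca-2,6,10-trien-1-yl]-4-methoxy-6-methylphenol, via allylic mesylate 28 (not isolated)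
Conditions: MsCl (1.2 equiv), Et3N (1.5 equiv), THF, −40 °C; then LiEt3BH (3 equiv), −40 to 0 °C
Reagents that add atoms: none
Why: Sulfonylation followed by SN2 hydride displacement at the primary allylic carbon turns the C3 hydroxymethyl into the C3 methyl without moving or isomerising C2=C3, and no ester is present to be reduced.

Step 20
Reactants: 29 tert-butyldimethylsilyl ether of 2-[(2E,5R,6E,10E)-11-[(2S,4S)-4-(tert-butyldimethylsilyloxy)-5,5-dimethyltetrahydrofuran-2-yl]-3,7-dimethyl-5-(triethylsilyloxy)dodeca-2,6,10-trien-1-yl]-4-methoxy-6-methylphenol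
Product: 30 (2E,5R,6E,10E)-1-[2-(tert-butyldimethylsilyloxy)-5-methoxy-3-methylphenyl]-11-[(2S,4S)-4-(tert-butyldimethylsilyloxy)-5,5-dimethyltetrahydrofuran-2-yl]-3,7-dimethyldodeca-2,6,10-trien-5-ol
Conditions: pyridinium p-toluenesulfonate (0.2 equiv), MeOH/CH2Cl2, 0 °C
Reagents that add atoms: none
Why: Acid-catalysed methanolysis removes the triethylsilyl ether far faster than the aryl and the hindered secondary tert-butyldimethylsilyl ethers.

Step 21
Reactants: 30 (2E,5R,6E,10E)-1-[2-(tert-butyldimethylsilyloxy)-5-methoxy-3-methylphenyl]-11-[(2S,4S)-4-(tert-butyldimethylsilyloxy)-5,5-dimethyltetrahydrofuran-2-yl]-3,7-dimethyldodeca-2,6,10-trien-5-ol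
Product: 31 (2E,5R,6E,10E)-1-[2-(tert-butyldimethylsilyloxy)-5-methoxy-3-methylphenyl]-11-[(2S,4S)-4-(tert-butyldimethylsilyloxy)-5,5-dimethyltetrahydrofuran-2-yl]-3,7-dimethyldodeca-2,6,10-trien-5-yl acetate
Conditions: Ac2O, pyridine, DMAP (cat.), CH2Cl2, 0 °C to rt
Reagents that add atoms: acetic anhydride, CC(=O)OC(C)=O
Why: DMAP-catalysed acetylation of the only free hydroxyl installs the C5 acetate with retention at C5.

Step 22
Reactants: 31 (2E,5R,6E,10E)-1-[2-(tert-butyldimethylsilyloxy)-5-methoxy-3-methylphenyl]-11-[(2S,4S)-4-(tert-butyldimethylsilyloxy)-5,5-dimethyltetrahydrofuran-2-yl]-3,7-dimethyldodeca-2,6,10-trien-5-yl acetate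
Product: 32 (2E,5R,6E,10E)-1-(2-hydroxy-5-methoxy-3-methylphenyl)-11-[(2S,4S)-4-hydroxy-5,5-dimethyltetrahydrofuran-2-yl]-3,7-dimethyldodeca-2,6,10-trien-5-yl acetate (CNP0148147.2)
Conditions: HF·pyridine, pyridine, THF, 0 °C to rt
Reagents that add atoms: none
Why: Fluoride-mediated Si–O cleavage buffered with pyridine removes both tert-butyldimethylsilyl groups while sparing the allylic acetate and avoiding acid-induced chroman formation.

Compound list
1 | 4-methoxy-2-methylphenol | COc1ccc(O)c(C)c1 | starting material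
2 | allyl bromide | C=CCBr | starting material
3 | allyl 4-methoxy-2-methylphenyl ether | COc1ccc(OCC=C)c(C)c1 | intermediate
4 | 6-allyl-4-methoxy-2-methylcyclohexa-2,4-dien-1-one (Claisen dienone, racemic) | COC1=CC(CC=C)C(=O)C(C)=C1 | intermediate
5 | 2-allyl-4-methoxy-6-methylphenol | COc1cc(C)c(O)c(CC=C)c1 | intermediate
6 | geranyl acetate, (2E)-3,7-dimethylocta-2,6-dien-1-yl acetate | CC(=O)OC/C=C(\C)CCC=C(C)C | starting material
7 | (2E,6E)-8-hydroxy-3,7-dimethylocta-2,6-dien-1-yl acetate | CC(=O)OC/C=C(\C)CC/C=C(\C)CO | intermediate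
8 | (2E,6E)-3,7-dimethyl-8-oxoocta-2,6-dien-1-yl acetate | CC(=O)OC/C=C(\C)CC/C=C(\C)C=O | intermediate
9 | O-bis(isopinocampheyl)boryl derivative (borinate ester) of 10 | CC(=O)OC/C=C(\C)CC/C=C(\C)[C@@H](OB([C@@H]1C[C@@H]2C[C@H]([C@H]1C)C2(C)C)[C@@H]1C[C@@H]2C[C@H]([C@H]1C)C2(C)C)CC=C | intermediate
10 | (2E,6E,8S)-8-hydroxy-3,7-dimethylundeca-2,6,10-trien-1-yl acetate | CC(=O)OC/C=C(\C)CC/C=C(\C)[C@@H](O)CC=C | intermediate
11 | (2E,6E,8S)-8-hydroxy-3,7,11-trimethyldodeca-2,6,10-trien-1-yl acetate | CC(=O)OC/C=C(\C)CC/C=C(\C)[C@@H](O)CC=C(C)C | intermediate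
12 | (2E,6E,8S)-3,7,11-trimethyldodeca-2,6,10-triene-1,8-diyl diacetate | CC(=O)OC/C=C(\C)CC/C=C(\C)[C@@H](OC(C)=O)CC=C(C)C | intermediate
13 | (2E,6E,8S)-9-[(2S)-3,3-dimethyloxiran-2-yl]-3,7-dimethylnona-2,6-diene-1,8-diyl diacetate | CC(=O)OC/C=C(\C)CC/C=C(\C)[C@@H](OC(C)=O)C[C@@H]1OC1(C)C | intermediate
14 | (2E,6E,8S)-9-[(2S)-3,3-dimethyloxiran-2-yl]-3,7-dimethylnona-2,6-diene-1,8-diol | OC/C=C(\C)CC/C=C(\C)[C@@H](O)C[C@@H]1OC1(C)C | intermediate
15 | (3S,5S)-5-[(2E,6E)-8-hydroxy-6-methylocta-2,6-dien-2-yl]-2,2-dimethyltetrahydrofuran-3-ol | OC/C=C(\C)CC/C=C(\C)[C@@H]1C[C@H](O)C(C)(C)O1 | intermediate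
16 | (2E,6E)-7-[(2S,4S)-4-hydroxy-5,5-dimethyltetrahydrofuran-2-yl]-3-methylocta-2,6-dienal | O=C/C=C(\C)CC/C=C(\C)[C@@H]1C[C@H](O)C(C)(C)O1 | intermediate
17 | (2E,6E)-7-[(2S,4S)-4-(tert-butyldimethylsilyloxy)-5,5-dimethyltetrahydrofuran-2-yl]-3-methylocta-2,6-dienal | O=C/C=C(\C)CC/C=C(\C)[C@@H]1C[C@H](O[Si](C)(C)C(C)(C)C)C(C)(C)O1 | intermediate
18 | methyl 2-(bromomethyl)acrylate | COC(=O)C(=C)CBr | starting material
19 | trimethylsilyl ether of 20 | COC(=O)C(=C)C[C@H](/C=C(\C)CC/C=C(\C)[C@@H]1C[C@H](O[Si](C)(C)C(C)(C)C)C(C)(C)O1)O[Si](C)(C)C | intermediate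
20 | methyl (4R,5E,9E)-10-[(2S,4S)-4-(tert-butyldimethylsilyloxy)-5,5-dimethyltetrahydrofuran-2-yl]-4-hydroxy-6-methyl-2-methylideneundeca-5,9-dienoate | COC(=O)C(=C)C[C@H](/C=C(\C)CC/C=C(\C)[C@@H]1C[C@H](O[Si](C)(C)C(C)(C)C)C(C)(C)O1)O | intermediate
21 | methyl (4R,5E,9E)-10-[(2S,4S)-4-(tert-butyldimethylsilyloxy)-5,5-dimethyltetrahydrofuran-2-yl]-6-methyl-2-methylidene-4-(triethylsilyloxy)undeca-5,9-dienoate | COC(=O)C(=C)C[C@H](/C=C(\C)CC/C=C(\C)[C@@H]1C[C@H](O[Si](C)(C)C(C)(C)C)C(C)(C)O1)O[Si](CC)(CC)CC | intermediate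
22 | (4R,5E,9E)-10-[(2S,4S)-4-(tert-butyldimethylsilyloxy)-5,5-dimethyltetrahydrofuran-2-yl]-6-methyl-2-methylidene-4-(triethylsilyloxy)undeca-5,9-dienoic acid | OC(=O)C(=C)C[C@H](/C=C(\C)CC/C=C(\C)[C@@H]1C[C@H](O[Si](C)(C)C(C)(C)C)C(C)(C)O1)O[Si](CC)(CC)CC | intermediate
23 | 2-allyl-4-methoxy-6-methylphenyl ester of 22 (metathesis precursor) | COc1cc(C)c(OC(=O)C(=C)C[C@H](/C=C(\C)CC/C=C(\C)[C@@H]2C[C@H](O[Si](C)(C)C(C)(C)C)C(C)(C)O2)O[Si](CC)(CC)CC)c(CC=C)c1 | intermediate
24 | 3-[(2R,3E,7E)-8-[(2S,4S)-4-(tert-butyldimethylsilyloxy)-5,5-dimethyltetrahydrofuran-2-yl]-4-methyl-2-(triethylsilyloxy)nona-3,7-dien-1-yl]-7-methoxy-9-methyl-1-benzoxepin-2(5H)-one | COc1cc(C)c2OC(=O)C(C[C@H](/C=C(\C)CC/C=C(\C)[C@@H]3C[C@H](O[Si](C)(C)C(C)(C)C)C(C)(C)O3)O[Si](CC)(CC)CC)=CCc2c1 | intermediate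
25 | 2-[(2Z,5R,6E,10E)-11-[(2S,4S)-4-(tert-butyldimethylsilyloxy)-5,5-dimethyltetrahydrofuran-2-yl]-3-(hydroxymethyl)-7-methyl-5-(triethylsilyloxy)dodeca-2,6,10-trien-1-yl]-4-methoxy-6-methylphenol | COc1cc(C)c(O)c(C/C=C(\CO)C[C@H](/C=C(\C)CC/C=C(\C)[C@@H]2C[C@H](O[Si](C)(C)C(C)(C)C)C(C)(C)O2)O[Si](CC)(CC)CC)c1 | intermediate
26 | sodium phenoxide of 25 | COc1cc(C)c([O-])c(C/C=C(\CO)C[C@H](/C=C(\C)CC/C=C(\C)[C@@H]2C[C@H](O[Si](C)(C)C(C)(C)C)C(C)(C)O2)O[Si](CC)(CC)CC)c1.[Na+] | intermediate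
27 | aryl tert-butyldimethylsilyl ether of 25 (C3 hydroxymethyl free) | COc1cc(C)c(O[Si](C)(C)C(C)(C)C)c(C/C=C(\CO)C[C@H](/C=C(\C)CC/C=C(\C)[C@@H]2C[C@H](O[Si](C)(C)C(C)(C)C)C(C)(C)O2)O[Si](CC)(CC)CC)c1 | intermediate
28 | methanesulfonate of 27 at the C3 hydroxymethyl group | COc1cc(C)c(O[Si](C)(C)C(C)(C)C)c(C/C=C(\COS(C)(=O)=O)C[C@H](/C=C(\C)CC/C=C(\C)[C@@H]2C[C@H](O[Si](C)(C)C(C)(C)C)C(C)(C)O2)O[Si](CC)(CC)CC)c1 | intermediate
29 | tert-butyldimethylsilyl ether of 2-[(2E,5R,6E,10E)-11-[(2S,4S)-4-(tert-butyldimethylsilyloxy)-5,5-dimethyltetrahydrofuran-2-yl]-3,7-dimethyl-5-(triethylsilyloxy)dodeca-2,6,10-trien-1-yl]-4-methoxy-6-methylphenol | COc1cc(C)c(O[Si](C)(C)C(C)(C)C)c(C/C=C(\C)C[C@H](/C=C(\C)CC/C=C(\C)[C@@H]2C[C@H](O[Si](C)(C)C(C)(C)C)C(C)(C)O2)O[Si](CC)(CC)CC)c1 | intermediate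
30 | (2E,5R,6E,10E)-1-[2-(tert-butyldimethylsilyloxy)-5-methoxy-3-methylphenyl]-11-[(2S,4S)-4-(tert-butyldimethylsilyloxy)-5,5-dimethyltetrahydrofuran-2-yl]-3,7-dimethyldodeca-2,6,10-trien-5-ol | COc1cc(C)c(O[Si](C)(C)C(C)(C)C)c(C/C=C(\C)C[C@H](/C=C(\C)CC/C=C(\C)[C@@H]2C[C@H](O[Si](C)(C)C(C)(C)C)C(C)(C)O2)O)c1 | intermediate
31 | (2E,5R,6E,10E)-1-[2-(tert-butyldimethylsilyloxy)-5-methoxy-3-methylphenyl]-11-[(2S,4S)-4-(tert-butyldimethylsilyloxy)-5,5-dimethyltetrahydrofuran-2-yl]-3,7-dimethyldodeca-2,6,10-trien-5-yl acetate | COc1cc(C)c(O[Si](C)(C)C(C)(C)C)c(C/C=C(\C)C[C@H](/C=C(\C)CC/C=C(\C)[C@@H]2C[C@H](O[Si](C)(C)C(C)(C)C)C(C)(C)O2)OC(C)=O)c1 | intermediate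
32 | (2E,5R,6E,10E)-1-(2-hydroxy-5-methoxy-3-methylphenyl)-11-[(2S,4S)-4-hydroxy-5,5-dimethyltetrahydrofuran-2-yl]-3,7-dimethyldodeca-2,6,10-trien-5-yl acetate | COc1cc(C)c(O)c(C/C=C(\C)C[C@H](/C=C(\C)CC/C=C(\C)[C@@H]2C[C@H](O)C(C)(C)O2)OC(C)=O)c1 | target

Total step count: 22. Longest linear sequence: 20 steps (6 to 32, steps 3–22); the phenol branch (steps 1–2) joins at step 15.

Steps most likely to fail

Step 16. Turnover at the hindered, electron-poor 1,1-disubstituted alkene may be slower than migration of the allyl double bond toward the arene (which would then close to a six-membered coumarin with loss of propene) or than intermolecular coupling at the allyl terminus. The fallback sets out from 17 and 1 and returns at 29; it builds C2=C3 by alkyne carbometalation and benzylic cross-coupling instead of metathesis. Asymmetric propargylation of 17 with B-allenyldiisopinocampheylborane of the (−)-α-pinene series (Re-face addition) should give the homopropargylic alcohol (4R,5E,9E)-10-[(2S,4S)-4-(tert-butyldimethylsilyloxy)-5,5-dimethyltetrahydrofuran-2-yl]-6-methylundeca-5,9-dien-1-yn-4-ol F1, which TESCl/imidazole converts to its triethylsilyl ether F2. Separately, magnesium-mediated ortho-formylation of 1 (MgCl2, Et3N, paraformaldehyde) should give 2-hydroxy-5-methoxy-3-methylbenzaldehyde F3; TBSCl/imidazole gives 2-(tert-butyldimethylsilyloxy)-5-methoxy-3-methylbenzaldehyde F4, NaBH4 gives [2-(tert-butyldimethylsilyloxy)-5-methoxy-3-methylphenyl]methanol F5, and an Appel reaction (CBr4, PPh3) gives the benzyl bromide 2-(bromomethyl)-4-methoxy-6-methylphenyl tert-butyldimethylsilyl ether F6. Zirconium-catalysed methylalumination of F2 (Me3Al, Cp2ZrCl2, CH2Cl2) adds methyl and aluminium syn across the alkyne to give the (E)-alkenyl(dimethyl)alane F7, which is coupled in the same flask with F6 (Pd(PPh3)4, THF, Negishi-type coupling) to give 29 with the C3 methyl cis to C1. Steps 20–22 then follow unchanged.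

Step 12. Facial discrimination may be poor at a β,β-disubstituted enal with no nearby stereocentre, or the chromium alkoxide may lactonise before it is silylated. The fallback sets out from 17 and 18 and returns at 20; it sets C5 by asymmetric reduction instead of asymmetric C–C bond formation. An indium-mediated Barbier allylation (In powder, THF/H2O, rt) should give the hydroxy ester as a mixture of C5 epimers, methyl (5E,9E)-10-[(2S,4S)-4-(tert-butyldimethylsilyloxy)-5,5-dimethyltetrahydrofuran-2-yl]-4-hydroxy-6-methyl-2-methylideneundeca-5,9-dienoate F8. MnO2 oxidises its allylic alcohol to the dienone methyl (5E,9E)-10-[(2S,4S)-4-(tert-butyldimethylsilyloxy)-5,5-dimethyltetrahydrofuran-2-yl]-6-methyl-2-methylidene-4-oxoundeca-5,9-dienoate F9. Corey–Bakshi–Shibata reduction of F9 with (S)-2-methyl-CBS-oxazaborolidine and catecholborane in toluene at −78 °C, the alkenyl group acting as the large substituent, should return 20 with the 5R configuration.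

Step 18. Discrimination between the phenoxide and the primary allylic hydroxyl may be incomplete, so that the alcohol is silylated as well or instead. The fallback sets out from 25 and returns at 29; it changes the order of events so that no selective protection is needed. The primary allylic alcohol of 25 is first converted with preformed PPh3/N-chlorosuccinimide (Appel-type, the phenol not reacting with the chlorophosphonium salt) to the allylic chloride 2-[(2Z,5R,6E,10E)-11-[(2S,4S)-4-(tert-butyldimethylsilyloxy)-5,5-dimethyltetrahydrofuran-2-yl]-3-(chloromethyl)-7-methyl-5-(triethylsilyloxy)dodeca-2,6,10-trien-1-yl]-4-methoxy-6-methylphenol F10. The phenol, now the only hydroxyl, is silylated with TBSOTf/2,6-lutidine at −78 °C to give the aryl tert-butyldimethylsilyl ether of F10, F11, and LiEt3BH then displaces chloride (SN2) to give 29.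

Further compounds
F1 | step 16 | (4R,5E,9E)-10-[(2S,4S)-4-(tert-butyldimethylsilyloxy)-5,5-dimethyltetrahydrofuran-2-yl]-6-methylundeca-5,9-dien-1-yn-4-ol | C#CC[C@@H](O)/C=C(\C)CC/C=C(\C)[C@@H]1C[C@H](O[Si](C)(C)C(C)(C)C)C(C)(C)O1
F2 | step 16 | triethylsilyl ether of F1 | C#CC[C@@H](O[Si](CC)(CC)CC)/C=C(\C)CC/C=C(\C)[C@@H]1C[C@H](O[Si](C)(C)C(C)(C)C)C(C)(C)O1
F3 | step 16 | 2-hydroxy-5-methoxy-3-methylbenzaldehyde | COc1cc(C)c(O)c(C=O)c1
F4 | step 16 | 2-(tert-butyldimethylsilyloxy)-5-methoxy-3-methylbenzaldehyde | COc1cc(C)c(O[Si](C)(C)C(C)(C)C)c(C=O)c1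
F5 | step 16 | [2-(tert-butyldimethylsilyloxy)-5-methoxy-3-methylphenyl]methanol | COc1cc(C)c(O[Si](C)(C)C(C)(C)C)c(CO)c1
F6 | step 16 | 2-(bromomethyl)-4-methoxy-6-methylphenyl tert-butyldimethylsilyl ether | COc1cc(C)c(O[Si](C)(C)C(C)(C)C)c(CBr)c1
F7 | step 16 | (E)-alkenyl(dimethyl)alane from methylalumination of F2 (aluminium on C2, cis to the C3 methyl) | C[Al](C)/C=C(\C)C[C@@H](O[Si](CC)(CC)CC)/C=C(\C)CC/C=C(\C)[C@@H]1C[C@H](O[Si](C)(C)C(C)(C)C)C(C)(C)O1
F8 | step 12 | methyl (5E,9E)-10-[(2S,4S)-4-(tert-butyldimethylsilyloxy)-5,5-dimethyltetrahydrofuran-2-yl]-4-hydroxy-6-methyl-2-methylideneundeca-5,9-dienoate, mixture of C4 (target C5) epimers | COC(=O)C(=C)CC(O)/C=C(\C)CC/C=C(\C)[C@@H]1C[C@H](O[Si](C)(C)C(C)(C)C)C(C)(C)O1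
F9 | step 12 | methyl (5E,9E)-10-[(2S,4S)-4-(tert-butyldimethylsilyloxy)-5,5-dimethyltetrahydrofuran-2-yl]-6-methyl-2-methylidene-4-oxoundeca-5,9-dienoate | COC(=O)C(=C)CC(=O)/C=C(\C)CC/C=C(\C)[C@@H]1C[C@H](O[Si](C)(C)C(C)(C)C)C(C)(C)O1
F10 | step 18 | 2-[(2Z,5R,6E,10E)-11-[(2S,4S)-4-(tert-butyldimethylsilyloxy)-5,5-dimethyltetrahydrofuran-2-yl]-3-(chloromethyl)-7-methyl-5-(triethylsilyloxy)dodeca-2,6,10-trien-1-yl]-4-methoxy-6-methylphenol | COc1cc(C)c(O)c(C/C=C(\CCl)C[C@H](/C=C(\C)CC/C=C(\C)[C@@H]2C[C@H](O[Si](C)(C)C(C)(C)C)C(C)(C)O2)O[Si](CC)(CC)CC)c1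
F11 | step 18 | aryl tert-butyldimethylsilyl ether of F10 | COc1cc(C)c(O[Si](C)(C)C(C)(C)C)c(C/C=C(\CCl)C[C@H](/C=C(\C)CC/C=C(\C)[C@@H]2C[C@H](O[Si](C)(C)C(C)(C)C)C(C)(C)O2)O[Si](CC)(CC)CC)c1
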